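**Side-product leak.** The proposed steps give side product no way back, so the next run hangs on how fast it grows.

| flask | starting material | temperature | remark | time |
|---|---|---|---|---|
| Saturday's | 1.2 M | 35 °C | run made earlier |  |
| zeta | 0.80 M | 35 °C |  | 25 d |
| beta | 0.80 M | 60 °C |  | 25 d |

Saturday's run (percent of the starting material charged)

| time / d | side product / % | open dimer / % | starting material / % | ring / % |
|---|---|---|---|---|
| 0.625 | 2.2 | 26.6 | 62.5 | 7.2 |
| 1.67 | 6.5 | 46.4 | 39.0 | 9.6 |
| 3.00 | 10.9 | 52.2 | 25.4 | 10.6 |
| 5.00 | 14.9 | 57.5 | 17.8 | 9.6 |

(each reading ± 1 percentage point)

- percentages count the starting material that a species holds: one open dimer or side product counts as two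
- the earlier runs were read with a standard deviation of 1 percentage point
- what may be going on: starting material <-> ring; starting material + ring -> side product; 2 starting material <-> open dimer
- the earlier runs do not show what temperature does; that part of a forecast is a guess

- which of these there is most of at the end, counted by the starting material in it, zeta (open dimer / ring / starting material / side product)
- which of these there is most of at the end, counted by the starting material in it, beta (open dimer / ring / starting material / side product)
- amount of the one of these that there is most of at the end, in percent of the starting material charged, zeta
- amount of the one of these that there is most of at the end, in percent of the starting material charged, beta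

Let a be the fraction of the charge still starting material. Saturday's last reading puts ring at 0.539 times a, and I hold that ratio for zeta. From 3.00 d to 5.00 d, Saturday's run gives 0.369 L mol⁻¹ d⁻¹. This is the leak coefficient, side product gained per day, divided by the charge and by a squared. The first reading gives the same measure for open dimer, 0.567 L mol⁻¹ d⁻¹. So the selectivity, read from these two stretches with their scatter, is 39.4% to side product.

**Two rounds.** My own reckoning for zeta assumes equal charge times time, so zeta at 7.50 d stands where Saturday's run ended. Round one, with no dimer reversal, takes a down to 7.08%, which leaves side product at 21.4% and open dimer at 67.7%.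

Round two puts that dimer back in. Saturday's late dimer gain falls short of its formation, which reads as reversal of about 0.00782 d⁻¹, a poor reading given the scatter. That returns 8.56% of the charge, and the selectivity share of it leaks. So I commit to open dimer 64.3% and side product 24.8%.

**The decision.** Saturday's run, at 35 °C, does not show the leak coefficient at 60 °C. So charge beta exactly as zeta, change the temperature alone, and sample both at 12.5 d and 25.0 d.

**The forecast.** It says open dimer at 40% for zeta, below my figure, and side product at 85% for beta, “guessing rates 6–10 times faster”.

**The result.** Zeta ends with open dimer at 55.9%, and beta with open dimer at 51.5%.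

    starting material ⇌ ring (K = 0.540, k = 0.00750 h⁻¹, Ea = 102 kJ mol⁻¹, ΔH = −51.0 kJ mol⁻¹)
    starting material + ring → side product (k = 0.0170 L mol⁻¹ h⁻¹, Ea = 68.0 kJ mol⁻¹)
    2 starting material ⇌ open dimer (K = 26.0 L mol⁻¹, k = 0.0120 L mol⁻¹ h⁻¹, Ea = 65.0 kJ mol⁻¹, ΔH = −9.00 kJ mol⁻¹)
    (constants at 35 °C)

**Leak reread.** Between the two samples, zeta's leak coefficient is 0.413 L mol⁻¹ d⁻¹, beside Saturday's 0.369 L mol⁻¹ d⁻¹. Beta's is 0.719 L mol⁻¹ d⁻¹, a factor of 1.74 above zeta's, while ring over starting material at the end is 0.120 in beta against 0.513 in zeta. Open dimer stays ahead in beta because ring returns to starting material and the time is 25 d, not 250 d. Without that return, beta's dimer is 2.33%, and at the longer time it is 3.20%.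

(All runs were generated by integration from invented constants, noise included.)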